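# Total synthesis of calyxin B

**Assumptions**
- 2,4-Dihydroxy-6-methoxyacetophenone is treated as a purchasable building block.
- The enantiomers of the pinene-derived allylborane (step 3) and the BINOL catalyst (step 7) are chosen to give (3S) and (7S). The sense of step 3 is assigned from memory of the literature models, and both senses should be checked (Mosher ester for C3, HPLC for C7).
- In step 7, C3′ is assumed to react in preference to C5′. C3′ lies between two OH groups, and both can form the ortho-quinone methide. C5′ lies between OH and OMe.

## Retrosynthetic overview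
1. Calyxin B ⇒ global deprotection ⇐ Claisen–Schmidt condensation of acetophenone **11** with 4-MOMO-benzaldehyde **9**. This is the last C–C bond formed.
2. Key bold step: the C3′–C7 bond and the C7 diarylmethine stereocentre form in one catalytic enantioselective three-component Petasis-type coupling. The partners are acetophenone **10**, aldehyde **9** and an (E)-alkenyl-Bpin **7** that already carries the C3 stereocentre. It proceeds through a chiral-biphenol-bound o-quinone methide.
3. The alkenyl-Bpin comes from an (S)-homoallylic alcohol (Brown allylation of a 3-arylpropanal) by cross-metathesis with vinyl-Bpin.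
4. No new rings are formed. All three arenes are carried in intact.

## Forward route

**Step 1**
Reactants: **1** methyl 3-(4-hydroxyphenyl)propanoate
Product: **2** methyl 3-[4-(methoxymethoxy)phenyl]propanoate
Conditions: MOMCl, i-Pr2NEt, CH2Cl2, 0 °C→rt
Reagents that add atoms: MOMCl, COCCl
Why: Phenol O-alkylation gives a MOM ether that is base-stable and removable in the final step alongside the other protecting groups.

**Step 2**
Reactants: **2**
Product: **3** 3-[4-(methoxymethoxy)phenyl]propanal
Conditions: DIBAL-H (1.05 equiv), CH2Cl2, –78 °C
Reagents that add atoms: none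
Why: Low-temperature DIBAL-H stops at the aldehyde stage through a stable aluminium hemiacetal (ester-to-aldehyde partial reduction).

**Step 3**
Reactants: **3**
Product: **4** (S)-1-[4-(methoxymethoxy)phenyl]hex-5-en-3-ol
Conditions: B-allyldiisopinocampheylborane (from (–)-α-pinene), Et2O, –78 °C; then NaOH, H2O2
Reagents that add atoms: allyl-B(Ipc)2, C=CCB(C1CC2CC(C1C)C2(C)C)C1CC2CC(C1C)C2(C)C (the allyl group is transferred)
Why: Brown asymmetric allylboration goes through a chair Zimmerman–Traxler transition state, and the chiral pinene ligands set the aldehyde face, which sets C3 as (S).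

**Step 4**
Reactants: **4**
Product: **5** (S)-tert-butyl{[1-(4-MOMO-phenyl)hex-5-en-3-yl]oxy}dimethylsilane (TBS ether of **4**)
Conditions: TBSCl, imidazole, DMF, rt
Reagents that add atoms: TBSCl, CC(C)(C)[Si](C)(C)Cl
Why: Silylation masks the secondary OH so it cannot trap the o-quinone methide or exchange with boron in step 7. The carbinol centre is untouched.

**Step 5**
Reactants: **5**, **6** vinyl-Bpin
Product: **7** (S,E)-alkenyl pinacolboronate
Conditions: Grubbs II (5 mol%), CH2Cl2, 40 °C, open to N2 flow (ethylene removal)
Reagents that add atoms: none (**6**, C=CB1OC(C)(C)C(C)(C)O1, is the numbered reactant)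
Why: Cross-metathesis of a terminal alkene with vinyl-Bpin gives the thermodynamic (E)-alkenylboronate; the MOM and OTBS groups and the stereocentre are inert.

**Step 6**
Reactants: **8** 4-hydroxybenzaldehyde
Product: **9** 4-(methoxymethoxy)benzaldehyde
Conditions: MOMCl, i-Pr2NEt, CH2Cl2, 0 °C→rt
Reagents that add atoms: MOMCl, COCCl
Why: Phenol O-alkylation gives a protected aldehyde that is suitable for both the key step and the Claisen–Schmidt step.

**Step 7**
Reactants: **10** 2,4-dihydroxy-6-methoxyacetophenone (2.5 equiv), **9** (1.0 equiv), **7** (1.5 equiv)
Product: **11** (S,E)-acetophenone bearing the C7 diarylallyl unit at C3′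
Conditions: 3,3′-Br2-BINOL (20 mol%) of the hand that gives (7S), PhMe, 4 Å MS, 60 °C, 48 h
Reagents that add atoms: none (HOBpin is the by-product)
Why: Proposed new method: the phenol exchanges onto the chiral alkenyl-boronate, and ortho-hydroxyalkylation with **9** followed by loss of the benzylic oxygen gives an o-quinone methide. The quinone methide is bound to the BINOL-boron centre, and the (E)-alkenyl group is delivered through a closed six-membered transition state with retention of alkene geometry; this sets C7 as (S) and leaves C3 untouched. The closest known reactions are the chiral-biphenol-catalysed addition of alkenylboronates to o-quinone methides (from o-hydroxybenzhydrols) and Petasis-type coupling of phenols, aldehydes and boronic acids. Excess phenol suppresses bis-alkylation.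

**Step 8**
Reactants: **11**, **9** (1.5 equiv)
Product: **12** fully protected chalcone (E-enone)
Conditions: KOH (aq, 50%), EtOH, rt, 48–72 h
Reagents that add atoms: none (**9** is the numbered reactant; H2O is lost)
Why: Claisen–Schmidt aldol condensation, with E1cB dehydration giving the (E)-enone. The aryl-MOM groups and the alkyl OTBS survive base, and the non-acidic doubly benzylic C7–H is not epimerised.

**Step 9**
Reactants: **12**
Product: **13** calyxin B
Conditions: 3 M HCl, MeOH, 40 °C, 8 h
Reagents that add atoms: none
Why: Acid cleaves the three aryl MOM acetals and the secondary TBS ether in one operation. The C7 centre has no leaving group, so it cannot ionise and is not racemised, and the chalcone and the (E)-alkene are unaffected.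

**Checks**
- Target SMILES re-read: a 2′,4′-dihydroxy-6′-methoxychalcone with a 4-hydroxyphenyl β-ring, substituted at C3′ by (S)-CH(4-HOC6H4)–CH=CH(E)–CH2–(S)-CH(OH)–CH2CH2–C6H4OH, with six OH and one OMe in total.
- Atom bookkeeping: step 7 is ArH + ArCHO + R–Bpin → Ar–CH(Ar′)–R + HOBpin, and step 8 loses H2O.
- C3 is set in step 3 and is unchanged through steps 4–9. C7 is set in step 7 and is unchanged through steps 8–9. The alkene geometry is set in step 5 and retained.

## Compound list
1 | methyl 3-(4-hydroxyphenyl)propanoate | COC(=O)CCc1ccc(O)cc1 | starting material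
2 | methyl 3-[4-(methoxymethoxy)phenyl]propanoate | COC(=O)CCc1ccc(OCOC)cc1 | intermediate
3 | 3-[4-(methoxymethoxy)phenyl]propanal | O=CCCc1ccc(OCOC)cc1 | intermediate
4 | (S)-1-[4-(methoxymethoxy)phenyl]hex-5-en-3-ol | C=CC[C@@H](O)CCc1ccc(OCOC)cc1 | intermediate
5 | TBS ether of 4 | C=CC[C@@H](O[Si](C)(C)C(C)(C)C)CCc1ccc(OCOC)cc1 | intermediate
6 | vinylboronic acid pinacol ester | C=CB1OC(C)(C)C(C)(C)O1 | starting material
7 | (S,E)-alkenyl-Bpin | CC1(C)OB(OC1(C)C)/C=C/C[C@@H](O[Si](C)(C)C(C)(C)C)CCc1ccc(OCOC)cc1 | intermediate
8 | 4-hydroxybenzaldehyde | O=Cc1ccc(O)cc1 | starting material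
9 | 4-(methoxymethoxy)benzaldehyde | COCOc1ccc(C=O)cc1 | intermediate
10 | 2,4-dihydroxy-6-methoxyacetophenone | COc1cc(O)cc(O)c1C(C)=O | starting material
11 | C3′-substituted acetophenone (7S,3S) | COc1cc(O)c([C@@H](/C=C/C[C@@H](O[Si](C)(C)C(C)(C)C)CCc2ccc(OCOC)cc2)c2ccc(OCOC)cc2)c(O)c1C(C)=O | intermediate
12 | protected chalcone | COc1cc(O)c([C@@H](/C=C/C[C@@H](O[Si](C)(C)C(C)(C)C)CCc2ccc(OCOC)cc2)c2ccc(OCOC)cc2)c(O)c1C(=O)/C=C/c1ccc(OCOC)cc1 | intermediate
13 | calyxin B | COc1cc(O)c([C@@H](/C=C/C[C@@H](O)CCc2ccc(O)cc2)c2ccc(O)cc2)c(O)c1C(=O)/C=C/c1ccc(O)cc1 | target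

## Totals
- Total steps: 9.
- Longest linear sequence: 8 steps (1→2→3→4→5→7→8→9, counted by step number), starting from **1**.

## Three steps most likely to fail
1. **Step 7, three-component coupling.** Risks are C3′ versus C5′ regiochemistry, the ee, and bis-alkylation. Fallback: change the approach to an Ir/phosphoramidite branched-selective allylic Friedel–Crafts reaction of 4-MOMO-cinnamyl carbonate with **10**, giving the 3,3-diarylpropene, followed by E-selective cross-metathesis with **5**.
2. **Step 8, Claisen–Schmidt on the free 2′,4′-diphenol.** The phenoxide may deactivate enolisation, and flavanone formation is possible. Fallback: reorder the sequence by making the MOM-protected cardamonin-type chalcone from **10** and **9** first, then run the key coupling on that chalcone.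
3. **Step 9, global deprotection.** Retro-Friedel–Crafts, chromane formation or alkene isomerisation under acid are possible. Fallback: swap the protecting-group set, using allyl aryl ethers and a TBS ether, removed with Pd(PPh3)4/K2CO3–MeOH and then TBAF/AcOH, so no Brønsted acid is needed.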